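**Retrosynthetic overview**

1. Ring numbering: C1 (alkylidene carbon), C2, C3, C4 (C(OH)CH3), C5 (quaternary C), C6 (CH–hydroxypropyl); β is the face of the C4 methyl, α the face of the C4 hydroxyl. The feature used: C1 and C4 are 1,4-related and each carries a carbon branch on the β face, so the cyclohexane is one ring of a bicyclo[2.2.2]oct-5-ene whose C=C bridge holds the future C4 methyl carbon and the future enal carbon with its methyl group.
2. Late disconnections: the oxirane (last ring formed) by hydroxyl-directed epoxidation; the C5 side chain by B-alkyl Suzuki coupling of a C5 vinyl group with an (E,E)-alkenyl iodide built by two Zr-catalysed carboaluminations from an (S)-homopropargylic alcohol.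
3. The enal comes from a C1 acetyl group (enol triflate, Pd carbonylation, reduction, oxidation) and the C4 methyl from a C4 formyl group (reduction, mesylate, spiro-oxirane, hydride); both carbonyls arise by ozonolysis of the C=C bridge.
4. Key disconnection: Diels–Alder reaction of 1-silyloxy-3-methylcyclohexa-1,3-diene with citraconic anhydride, forming C4–C5 and C1–C6 and the only carbocycle; the racemic adduct is resolved as its hemiester salt.
5. C6 is formed cis to the C5 carboxyl. It is inverted only after the bridge is cut, at the aldehyde stage, where the chair makes the trans isomer clearly more stable (in the bicycle the equilibrium is not reliably on the trans side). The C5 and C6 carboxyl carbons become the side-chain anchor and the hydroxypropyl group.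

Key step: step 2

Remark: the cycloaddition is run without absolute control, so 5 and 6 are racemates (their SMILES show the enantiomer carried on); which antipode of 1-phenylethylamine gives the less soluble salt of the required acid is settled by experiment, and the route is written for that one.

**Route**

Step 1
Reactants: 1 3-methylcyclohex-2-en-1-one
Product: 3 tert-butyldimethyl[(3-methylcyclohexa-1,3-dien-1-yl)oxy]silane, via bromomagnesium dienolate 2 (not isolated)
Conditions: MeMgBr, FeCl3 (3 mol%), Et2O, −20 → 0 °C; then TBSCl, Et3N, HMPA, rt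
Reagents that add atoms: tert-butyldimethylsilyl chloride, CC(C)(C)[Si](C)(C)Cl
Why: Iron-catalysed γ-deprotonation of the enone by the Grignard reagent should give the extended (thermodynamic) magnesium dienolate, whose O-silylation (silyl dienol ether formation) furnishes the linear 1-silyloxy-1,3-diene and not the cross-conjugated isomer obtained with kinetic amide bases.

Step 2
Reactants: 3 silyloxydiene; 4 citraconic anhydride
Product: 5 racemic endo adduct (1-(tert-butyldimethylsilyloxy)-2,5-dimethylbicyclo[2.2.2]oct-5-ene-2,3-dicarboxylic anhydride; both carbonyls syn to the C=C bridge)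
Conditions: toluene, BHT (cat.), 90 °C, sealed tube
Reagents that add atoms: none
Why: Normal-electron-demand, concerted but asynchronous [4+2] cycloaddition (Diels–Alder) of an electron-rich 1-silyloxydiene with a cyclic maleic-type anhydride, the closest known cases being additions of 1-alkoxy- and 1-silyloxy-1,3-dienes to citraconic and maleic anhydride. The bond from the unsubstituted diene terminus (future C1) to the CH carbon of the anhydride (future C6) leads and the bond from the silyloxy terminus (C4) to the methyl-bearing carbon (C5) follows, so the cyclohexane C1–C6 closes by cycloaddition, suprafacially on both partners, as one ring of a bicyclo[2.2.2]octene. The step needs this regiochemistry, and it is secured by polarisation: the oxygen donor and the 3-methyl group both raise the HOMO coefficient at the free terminus, and the CH carbon of the anhydride is its less hindered, more electrophilic end. C4 and C1 are fixed by the bridged topology; C5 and C6 follow from the cis geometry of the anhydride and the endo rule (secondary overlap of both carbonyls with the diene), which places the C5 carboxyl carbon syn to the C=C bridge, that is cis to the later C4 methyl and trans to the C4 oxygen as in the target. C6 emerges cis to the C5 carboxyl and is inverted in step 8. No absolute control is exerted, so the adduct is racemic and is resolved in steps 4 and 5.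

Step 3
Reactants: 5 racemic anhydride
Product: 6 racemic hemiester (C6 methyl ester and C5 carboxylic acid; both cis and syn to the C=C bridge)
Conditions: MeOH, Et3N, DMAP (cat.), CH2Cl2, 0 °C → rt; aq. citric acid
Reagents that add atoms: methanol, CO
Why: Nucleophile-catalysed alcoholysis of a cyclic anhydride, in which methanol should enter at the C6 carbonyl because the C5 carbonyl is flanked by the quaternary carbon and the silyloxy bridgehead; no stereocentre is touched.

Step 4
Reactants: 6 racemic hemiester; 7 1-phenylethylamine (antipode chosen to crystallise the required acid)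
Product: 8 1-phenylethylammonium salt of the hemiester enantiomer that carries the target configuration at C4 and C5
Conditions: 7 (1.0 equiv), EtOAc, crystallisation; recrystallised to constant rotation
Reagents that add atoms: none
Why: Classical resolution, in which the enantiomeric acids form diastereomeric salts with the enantiopure amine and fractional crystallisation should deliver the salt of one acid; no stereocentre is created.

Step 5
Reactants: 8 resolved salt
Product: 10 enantiopure dimethyl ester (C4 OTBS; C5 CH3 and CO2Me; C6 CO2Me cis to the C5 ester), via free acid 9 (not isolated)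
Conditions: 1 M HCl/EtOAc partition; then MeI, K2CO3, DMF, rt
Reagents that add atoms: iodomethane, CI
Why: Acidification frees the carboxylic acid and SN2 O-alkylation of its potassium carboxylate esterifies the hindered acid without touching the α-centres.

Step 6
Reactants: 10 dimethyl ester
Product: 13 bis(dimethyl acetal) diester (cyclohexane with C1 β-C(OMe)2CH3; C4 β-CH(OMe)2 and α-OTBS; C5 β-CO2Me and α-CH3; C6 β-CO2Me), via ozonide 11 (not isolated), via keto aldehyde 12 (not isolated)
Conditions: O3, CH2Cl2, −78 °C; PPh3, −78 °C → rt; then HC(OMe)3, MeOH, TsOH·H2O (cat.), rt; Et3N quench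
Reagents that add atoms: trimethyl orthoformate, COC(OC)OC
Why: Ozonolysis with reductive work-up cleaves the only C=C and turns the bicyclo[2.2.2]octene into the cyclohexane with cis C4 formyl and C1 acetyl groups; acid-catalysed acetalisation with excess orthoformate then masks both carbonyls for the base and hydride steps that follow, with the ring stereocentres untouched.

Step 7
Reactants: 13 bis-acetal diester
Product: 14 C6 aldehyde (6β-formyl; cis to the C5 ester)
Conditions: DIBAL-H (1.1 equiv), CH2Cl2, −78 °C; MeOH, then aq. Rochelle salt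
Reagents that add atoms: none
Why: Partial reduction of an ester by DIBAL-H at low temperature (stable tetrahedral aluminate) should be selective for the C6 ester on a tertiary carbon over the C5 ester on a quaternary carbon flanked by two fully substituted neighbours.

Step 8
Reactants: 14 cis aldehyde
Product: 15 epimerised aldehyde (6α-formyl; trans to the C5 ester)
Conditions: DBU (0.2 equiv), CH2Cl2, rt
Reagents that add atoms: none
Why: Base-mediated epimerisation α to the aldehyde through its enolate under thermodynamic control; in the monocyclic chair the all-cis array of the C4, C5, C6 and C1 carbon substituents forces a syn-diaxial pair, which inversion at C6 removes (formyl equatorial), so the target configuration at C6 should result.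

Step 9
Reactants: 15 trans aldehyde
Product: 16 (E)-enoate (C6 α-CH=CH–CO2Me)
Conditions: Ph3P=CHCO2Me, toluene, 80 °C
Reagents that add atoms: methyl (triphenylphosphoranylidene)acetate, COC(=O)C=P(c1ccccc1)(c1ccccc1)c1ccccc1
Why: Wittig olefination with a stabilised ylide, E-selective and mild enough not to disturb the equilibrated C6 centre.

Step 10
Reactants: 16 enoate
Product: 17 saturated diester (C6 α-CH2CH2CO2Me)
Conditions: H2 (1 atm), Pd/C (10%), EtOAc, rt
Reagents that add atoms: none
Why: Heterogeneous catalytic hydrogenation of the only C=C; acetals, silyl ether and esters are inert.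

Step 11
Reactants: 17 diester
Product: 18 diol (C5 β-CH2OH; C6 α-(CH2)3OH)
Conditions: LiAlH4, THF, 0 °C → reflux
Reagents that add atoms: none
Why: LiAlH4 reduction of both esters to primary alcohols, the hindered C5 ester needing heat; acetals and the silyl ether are stable to hydride.

Step 12
Reactants: 18 diol
Product: 19 mono-pivalate (C6 α-(CH2)3OPiv; C5 β-CH2OH free)
Conditions: PivCl (1.05 equiv), pyridine, CH2Cl2, −20 °C
Reagents that add atoms: pivaloyl chloride, CC(C)(C)C(Cl)=O
Why: Sterically controlled acylation, in which the bulky acid chloride should esterify the unhindered primary hydroxyl and leave the neopentyl-type C5 hydroxymethyl group free.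

Step 13
Reactants: 19 alcohol
Product: 20 C5 aldehyde (C5 β-CHO)
Conditions: Dess–Martin periodinane, NaHCO3, CH2Cl2, rt
Reagents that add atoms: none
Why: Dess–Martin oxidation of the remaining primary alcohol to a non-enolisable aldehyde under buffered conditions that spare the acetals.

Step 14
Reactants: 20 aldehyde
Product: 21 C5 vinyl compound (C5 β-CH=CH2)
Conditions: Ph3PCH3Br, KOtBu, THF, 0 °C → rt
Reagents that add atoms: methyltriphenylphosphonium bromide, C[P+](c1ccccc1)(c1ccccc1)c1ccccc1.[Br-]
Why: Wittig methylenation of the hindered, non-enolisable aldehyde with the unstabilised ylide installs the vinyl group that will carry the side chain.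

Step 15
Reactants: 21 bis-acetal
Product: 22 keto aldehyde (C1 β-acetyl; C4 β-CHO and α-OTBS)
Conditions: CF3CO2H/H2O (9:1), CH2Cl2, 0 °C
Reagents that add atoms: water, O
Why: Acid-catalysed acetal hydrolysis releases the C1 acetyl and C4 formyl groups, while the hindered tertiary silyl ether and the pivalate should survive the cold, brief acid treatment.

Step 16
Reactants: 22 keto aldehyde
Product: 23 keto alcohol (C4 β-CH2OH; C1 acetyl kept)
Conditions: NaBH4 (0.3 equiv), EtOH/CH2Cl2, −78 °C; AcOH quench at −78 °C
Reagents that add atoms: none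
Why: Chemoselective borohydride reduction at low temperature, the α-oxygenated aldehyde being far more electrophilic than the methyl ketone; the cold acidic quench guards against silyl migration to the new primary alkoxide.

Step 17
Reactants: 23 keto alcohol
Product: 24 keto mesylate (C4 β-CH2OMs)
Conditions: MsCl, Et3N, CH2Cl2, 0 °C
Reagents that add atoms: methanesulfonyl chloride, CS(Cl)(=O)=O
Why: Sulfonylation of the primary alcohol through the sulfene, fast even at a neopentyl-type position; the mesylate can be neither displaced intermolecularly nor eliminated.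

Step 18
Reactants: 24 keto mesylate
Product: 25 (Z)-enol triflate (C1=C(CH3)OTf; triflate oxygen syn to C6 and methyl syn to C2)
Conditions: Tf2O, 2,6-di-tert-butyl-4-methylpyridine, CH2Cl2, 0 °C → rt
Reagents that add atoms: trifluoromethanesulfonic anhydride, O=S(=O)(OS(=O)(=O)C(F)(F)F)C(F)(F)F
Why: Enol triflate formation by O-sulfonylation of the ketone and proton loss from the triflyloxycarbenium ion, which with methyl sec-alkyl ketones favours the more substituted (Zaitsev) enol triflate; allylic 1,3-strain should place the larger methyl group beside C2 and the triflate oxygen beside the substituted C6.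

Step 19
Reactants: 25 enol triflate
Product: 26 (Z)-enoate (C1=C(CH3)CO2Me; ester syn to C6)
Conditions: Pd(OAc)2 (5 mol%), dppp (10 mol%), CO (1 atm), MeOH, Et3N, DMF, 60 °C
Reagents that add atoms: carbon monoxide, [C-]#[O+]; methanol, CO
Why: Palladium-catalysed alkoxycarbonylation of the enol triflate (oxidative addition, CO insertion, methanolysis) proceeds with retention of alkene geometry; cyclisation onto the C5 vinyl group would need a bridgehead alkene and is not expected.

Step 20
Reactants: 26 enoate mesylate
Product: 28 spiro-epoxide (C4 oxirane; oxygen α and CH2 β), via hydroxy mesylate 27 (not isolated)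
Conditions: TBAF, THF, 50 °C
Reagents that add atoms: none
Why: Fluoride-mediated desilylation frees the C4 alkoxide, which closes the oxirane by intramolecular SN2 displacement of the neighbouring mesylate (3-exo-tet); the C4–O bond is not broken, so the C4 configuration is kept.

Step 21
Reactants: 29 3-methylbut-2-enal; 30 allenylboronic acid pinacol ester
Product: 32 (S)-6-methylhept-5-en-1-yn-4-ol, via pinacol borate 31 (not isolated)
Conditions: (S)-TRIP [(S)-3,3'-bis(2,4,6-triisopropylphenyl)-1,1'-binaphthyl-2,2'-diyl hydrogen phosphate] (5 mol%), 4 Å MS, toluene, −20 °C; aq. NaHCO3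
Reagents that add atoms: none
Why: Chiral phosphoric acid-catalysed propargylboration of the aldehyde by the allenylboronate through a closed six-membered SE2' transition state, in which the (S)-catalyst is expected to leave the Si face of the aldehyde open and so to set the (S)-carbinol.

Step 22
Reactants: 32 alcohol
Product: 33 TBS ether of 32
Conditions: TBSCl, imidazole, DMF, rt
Reagents that add atoms: tert-butyldimethylsilyl chloride, CC(C)(C)[Si](C)(C)Cl
Why: Standard imidazole-promoted silylation of a secondary alcohol.

Step 23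
Reactants: 33 alkyne
Product: 35 (S,E)-4-(tert-butyldimethylsilyloxy)-1-iodo-2,6-dimethylhepta-1,5-diene, via alkenylalane 34 (not isolated)
Conditions: AlMe3 (2.5 equiv), Cp2ZrCl2 (0.25 equiv), CH2Cl2, 0 °C → rt; then I2, THF, −30 °C
Reagents that add atoms: trimethylaluminium, C[Al](C)C; iodine, II
Why: Zirconium-catalysed carboalumination (Negishi) adds methyl and aluminium syn across the terminal alkyne with aluminium on the terminal carbon, and iodinolysis with retention gives the (E)-2-methyl-1-iodoalkene.

Step 24
Reactants: 36 4-(trimethylsilyl)but-3-yn-1-ol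
Product: 37 (4-iodobut-1-yn-1-yl)trimethylsilane
Conditions: I2, PPh3, imidazole, CH2Cl2, 0 °C
Reagents that add atoms: iodine, II
Why: Appel-type iodination of a primary alcohol.

Step 25
Reactants: 37 alkyl iodide; 35 alkenyl iodide
Product: 39 (S,E)-silyl-capped enyne (TMS–C≡C–CH2CH2–CH=C(CH3)–CH2–CH(OTBS)–CH=C(CH3)2), via alkylzinc iodide 38 (not isolated)
Conditions: Zn dust (activated with 1,2-dibromoethane/TMSCl), DMF, 40 °C; then 35, Pd(PPh3)4 (5 mol%), THF, rt → 45 °C
Reagents that add atoms: none
Why: Zinc insertion into the primary iodide followed by Negishi cross-coupling of the alkylzinc with the alkenyl iodide, which retains the E geometry.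

Step 26
Reactants: 39 alkynylsilane
Product: 40 terminal alkyne
Conditions: K2CO3, MeOH, rt
Reagents that add atoms: none
Why: Base-mediated protiodesilylation of the alkynylsilane, to which the silyl ether is inert.

Step 27
Reactants: 40 terminal alkyne
Product: 42 (S,1E,5E)-8-(tert-butyldimethylsilyloxy)-1-iodo-2,6,10-trimethylundeca-1,5,9-triene, via alkenylalane 41 (not isolated)
Conditions: AlMe3 (2.5 equiv), Cp2ZrCl2 (0.25 equiv), CH2Cl2, 0 °C → rt; then I2, THF, −30 °C
Reagents that add atoms: trimethylaluminium, C[Al](C)C; iodine, II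
Why: Second Negishi carboalumination–iodinolysis, again syn and terminal-selective, gives the second E trisubstituted alkene as its alkenyl iodide.

Step 28
Reactants: 28 vinyl spiro-epoxide; 42 alkenyl iodide
Product: 44 coupled enoate (full side chain on C5; C4 spiro-epoxide; pivalate; secondary OTBS), via B-alkyl-9-BBN borane 43 (not isolated)
Conditions: 9-BBN (1.5 equiv), THF, 0 °C → rt; then 42, PdCl2(dppf) (10 mol%), AsPh3, Cs2CO3, DMF/H2O, rt
Reagents that add atoms: none
Why: Anti-Markovnikov hydroboration of the monosubstituted C5 vinyl group with 9-BBN (the tetrasubstituted enoate alkene is inert) and B-alkyl Suzuki–Miyaura coupling with the alkenyl iodide, with retention of its geometry.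

Step 29
Reactants: 44 coupled enoate
Product: 45 triol (C1=C(CH3)CH2OH; C4 α-OH and β-CH3; C6 α-(CH2)3OH; secondary OTBS kept)
Conditions: LiAlH4, THF, −20 °C → rt
Reagents that add atoms: none
Why: One hydride reagent performs 1,2-reduction of the enoate to the allylic alcohol, SN2 opening of the spiro-epoxide at its CH2 terminus (giving the C4 methyl carbinol with C4 untouched) and cleavage of the pivalate.

Step 30
Reactants: 45 triol
Product: 46 (Z)-enal (C1=C(CH3)CHO)
Conditions: MnO2 (activated, excess), CH2Cl2, rt
Reagents that add atoms: none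
Why: MnO2 oxidises only the allylic primary alcohol, since the saturated primary and tertiary hydroxyls are inert to it and the secondary allylic oxygen is silylated.

Step 31
Reactants: 46 silyl ether
Product: 47 enal triol (free (S)-allylic alcohol)
Conditions: HF·pyridine, pyridine, THF, 0 °C → rt
Reagents that add atoms: none
Why: Buffered fluoride desilylation of the secondary allylic silyl ether under conditions that do not enolise the enal.

Step 32
Reactants: 47 enal triol
Product: 48 CNP0161066.1
Conditions: VO(acac)2 (5 mol%), t-BuOOH (in decane, 1.5 equiv), CH2Cl2, 0 °C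
Reagents that add atoms: tert-butyl hydroperoxide, CC(C)(C)OO
Why: Vanadium-catalysed hydroxyl-directed epoxidation, in which the allylic alkene should react far faster than the homoallylic one and the electron-poor enal alkene, and allylic 1,3-strain from the Z-methyl group holds the carbinol hydrogen in the alkene plane so that oxygen delivery gives mainly the threo epoxy alcohol (S carbinol, R oxirane carbon); any erythro isomer is removed by chromatography.

**Compound list**

1 | 3-methylcyclohex-2-en-1-one | CC1=CC(=O)CCC1 | starting material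
2 | bromomagnesium 3-methylcyclohexa-1,3-dien-1-olate (not isolated) | CC1=CCCC(O[Mg]Br)=C1 | intermediate
3 | tert-butyldimethyl[(3-methylcyclohexa-1,3-dien-1-yl)oxy]silane | CC1=CCCC(O[Si](C)(C)C(C)(C)C)=C1 | intermediate
4 | citraconic anhydride (3-methylfuran-2,5-dione) | CC1=CC(=O)OC1=O | starting material
5 | endo 1-(tert-butyldimethylsilyloxy)-2,5-dimethylbicyclo[2.2.2]oct-5-ene-2,3-dicarboxylic anhydride, racemate (one enantiomer drawn) | [C@H]12CC[C@](C=C2C)(O[Si](C)(C)C(C)(C)C)[C@@](C)(C(=O)OC3=O)[C@H]13 | intermediate
6 | 3-(methoxycarbonyl)-1-(tert-butyldimethylsilyloxy)-2,5-dimethylbicyclo[2.2.2]oct-5-ene-2-carboxylic acid, cis, racemate (one enantiomer drawn) | [C@H]12CC[C@](C=C2C)(O[Si](C)(C)C(C)(C)C)[C@@](C)(C(O)=O)[C@H]1C(=O)OC | intermediate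
7 | 1-phenylethylamine, single enantiomer (configuration of the amine not encoded in the SMILES of 7 and 8) | CC(N)c1ccccc1 | starting material
8 | 1-phenylethylammonium salt of the resolved hemiester | [C@H]12CC[C@](C=C2C)(O[Si](C)(C)C(C)(C)C)[C@@](C)(C(=O)[O-])[C@H]1C(=O)OC.CC([NH3+])c1ccccc1 | intermediate
9 | resolved hemiester, free acid (not isolated) | [C@H]12CC[C@](C=C2C)(O[Si](C)(C)C(C)(C)C)[C@@](C)(C(O)=O)[C@H]1C(=O)OC | intermediate
10 | dimethyl 1-(tert-butyldimethylsilyloxy)-2,5-dimethylbicyclo[2.2.2]oct-5-ene-2,3-dicarboxylate, cis esters syn to the C=C bridge, single enantiomer | [C@H]12CC[C@](C=C2C)(O[Si](C)(C)C(C)(C)C)[C@@](C)(C(=O)OC)[C@H]1C(=O)OC | intermediate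
11 | ozonide of 10 (1,2,4-trioxolane spanning C4 and C1; not isolated) | [C@H]12CC[C@](C3OC2(C)OO3)(O[Si](C)(C)C(C)(C)C)[C@@](C)(C(=O)OC)[C@H]1C(=O)OC | intermediate
12 | keto aldehyde diester: cyclohexane with C1 β-acetyl, C4 β-CHO/α-OTBS, C5 β-CO2Me/α-CH3, C6 β-CO2Me (not isolated) | CC(=O)[C@H]1CC[C@](C=O)(O[Si](C)(C)C(C)(C)C)[C@@](C)(C(=O)OC)[C@H]1C(=O)OC | intermediate
13 | bis(dimethyl acetal) diester: C1 β-C(OMe)2CH3, C4 β-CH(OMe)2/α-OTBS, C5 β-CO2Me/α-CH3, C6 β-CO2Me | CC(OC)(OC)[C@H]1CC[C@](C(OC)OC)(O[Si](C)(C)C(C)(C)C)[C@@](C)(C(=O)OC)[C@H]1C(=O)OC | intermediate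
14 | C6 β-aldehyde (as 13 with C6 β-CHO) | CC(OC)(OC)[C@H]1CC[C@](C(OC)OC)(O[Si](C)(C)C(C)(C)C)[C@@](C)(C(=O)OC)[C@H]1C=O | intermediate
15 | C6 α-aldehyde (C6 epimer of 14; formyl trans to the C5 ester) | CC(OC)(OC)[C@H]1CC[C@](C(OC)OC)(O[Si](C)(C)C(C)(C)C)[C@@](C)(C(=O)OC)[C@@H]1C=O | intermediate
16 | (E)-enoate: C6 α-CH=CH–CO2Me | CC(OC)(OC)[C@H]1CC[C@](C(OC)OC)(O[Si](C)(C)C(C)(C)C)[C@@](C)(C(=O)OC)[C@@H]1/C=C/C(=O)OC | intermediate
17 | saturated diester: C6 α-CH2CH2CO2Me, C5 β-CO2Me | CC(OC)(OC)[C@H]1CC[C@](C(OC)OC)(O[Si](C)(C)C(C)(C)C)[C@@](C)(C(=O)OC)[C@@H]1CCC(=O)OC | intermediate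
18 | diol: C5 β-CH2OH, C6 α-(CH2)3OH | CC(OC)(OC)[C@H]1CC[C@](C(OC)OC)(O[Si](C)(C)C(C)(C)C)[C@@](C)(CO)[C@@H]1CCCO | intermediate
19 | mono-pivalate: C6 α-(CH2)3OPiv, C5 β-CH2OH | CC(OC)(OC)[C@H]1CC[C@](C(OC)OC)(O[Si](C)(C)C(C)(C)C)[C@@](C)(CO)[C@@H]1CCCOC(=O)C(C)(C)C | intermediate
20 | C5 β-aldehyde | CC(OC)(OC)[C@H]1CC[C@](C(OC)OC)(O[Si](C)(C)C(C)(C)C)[C@@](C)(C=O)[C@@H]1CCCOC(=O)C(C)(C)C | intermediate
21 | C5 β-vinyl bis-acetal | CC(OC)(OC)[C@H]1CC[C@](C(OC)OC)(O[Si](C)(C)C(C)(C)C)[C@@](C)(C=C)[C@@H]1CCCOC(=O)C(C)(C)C | intermediate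
22 | keto aldehyde: C1 β-acetyl, C4 β-CHO/α-OTBS, C5 β-vinyl/α-CH3, C6 α-(CH2)3OPiv | CC(=O)[C@H]1CC[C@](C=O)(O[Si](C)(C)C(C)(C)C)[C@@](C)(C=C)[C@@H]1CCCOC(=O)C(C)(C)C | intermediate
23 | keto alcohol: C4 β-CH2OH | CC(=O)[C@H]1CC[C@](CO)(O[Si](C)(C)C(C)(C)C)[C@@](C)(C=C)[C@@H]1CCCOC(=O)C(C)(C)C | intermediate
24 | keto mesylate: C4 β-CH2OMs | CC(=O)[C@H]1CC[C@](COS(C)(=O)=O)(O[Si](C)(C)C(C)(C)C)[C@@](C)(C=C)[C@@H]1CCCOC(=O)C(C)(C)C | intermediate
25 | (Z)-enol triflate: C1=C(CH3)OTf, OTf syn to C6 | C/C(OS(=O)(=O)C(F)(F)F)=C1\CC[C@](COS(C)(=O)=O)(O[Si](C)(C)C(C)(C)C)[C@@](C)(C=C)[C@@H]1CCCOC(=O)C(C)(C)C | intermediate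
26 | (Z)-enoate: C1=C(CH3)CO2Me, ester syn to C6 | C/C(C(=O)OC)=C1\CC[C@](COS(C)(=O)=O)(O[Si](C)(C)C(C)(C)C)[C@@](C)(C=C)[C@@H]1CCCOC(=O)C(C)(C)C | intermediate
27 | hydroxy mesylate: C4 α-OH, β-CH2OMs (not isolated) | C/C(C(=O)OC)=C1\CC[C@](COS(C)(=O)=O)(O)[C@@](C)(C=C)[C@@H]1CCCOC(=O)C(C)(C)C | intermediate
28 | spiro-epoxide: C4 oxirane (O α, CH2 β), C5 β-vinyl, (Z)-enoate, pivalate | C/C(C(=O)OC)=C1\CC[C@@]2(CO2)[C@@](C)(C=C)[C@@H]1CCCOC(=O)C(C)(C)C | intermediate
29 | 3-methylbut-2-enal | CC(C)=CC=O | starting material
30 | allenylboronic acid pinacol ester | C=C=CB1OC(C)(C)C(C)(C)O1 | starting material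
31 | pinacol borate of 32 (not isolated) | C#CC[C@H](OB1OC(C)(C)C(C)(C)O1)C=C(C)C | intermediate
32 | (S)-6-methylhept-5-en-1-yn-4-ol | C#CC[C@H](O)C=C(C)C | intermediate
33 | (S)-tert-butyldimethyl[(6-methylhept-5-en-1-yn-4-yl)oxy]silane | C#CC[C@H](O[Si](C)(C)C(C)(C)C)C=C(C)C | intermediate
34 | (E)-alkenyl(dimethyl)alane from 33 (not isolated) | C[Al](C)/C=C(\C)C[C@H](O[Si](C)(C)C(C)(C)C)C=C(C)C | intermediate
35 | (S,E)-4-(tert-butyldimethylsilyloxy)-1-iodo-2,6-dimethylhepta-1,5-diene | I/C=C(\C)C[C@H](O[Si](C)(C)C(C)(C)C)C=C(C)C | intermediate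
36 | 4-(trimethylsilyl)but-3-yn-1-ol | C[Si](C)(C)C#CCCO | starting material
37 | (4-iodobut-1-yn-1-yl)trimethylsilane | C[Si](C)(C)C#CCCI | intermediate
38 | [4-(trimethylsilyl)but-3-yn-1-yl]zinc iodide (not isolated) | C[Si](C)(C)C#CCC[Zn]I | intermediate
39 | (S,E)-7-(tert-butyldimethylsilyloxy)-5,9-dimethyl-1-(trimethylsilyl)deca-4,8-dien-1-yne | C[Si](C)(C)C#CCC/C=C(\C)C[C@H](O[Si](C)(C)C(C)(C)C)C=C(C)C | intermediate
40 | (S,E)-7-(tert-butyldimethylsilyloxy)-5,9-dimethyldeca-4,8-dien-1-yne | C#CCC/C=C(\C)C[C@H](O[Si](C)(C)C(C)(C)C)C=C(C)C | intermediate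
41 | (E,E)-alkenyl(dimethyl)alane from 40 (not isolated) | C[Al](C)/C=C(\C)CC/C=C(\C)C[C@H](O[Si](C)(C)C(C)(C)C)C=C(C)C | intermediate
42 | (S,1E,5E)-8-(tert-butyldimethylsilyloxy)-1-iodo-2,6,10-trimethylundeca-1,5,9-triene | I/C=C(\C)CC/C=C(\C)CC[C@H](O[Si](C)(C)C(C)(C)C)C=C(C)C | intermediate
43 | B-alkyl-9-BBN borane: 28 with C5 β-CH2CH2–B(9-BBN) (not isolated) | C/C(C(=O)OC)=C1\CC[C@@]2(CO2)[C@@](C)(CCB3C4CCCC3CCC4)[C@@H]1CCCOC(=O)C(C)(C)C | intermediate
44 | coupled enoate: C5 β-(3E,7E)-side chain with (S)-OTBS, C4 spiro-epoxide, (Z)-enoate, pivalate | C/C(C(=O)OC)=C1\CC[C@@]2(CO2)[C@@](C)(CC/C=C(\C)CC/C=C(\C)C[C@H](O[Si](C)(C)C(C)(C)C)C=C(C)C)[C@@H]1CCCOC(=O)C(C)(C)C | intermediate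
45 | triol: (Z)-C1=C(CH3)CH2OH, C4 α-OH/β-CH3, C6 α-(CH2)3OH, side-chain OTBS | C/C(CO)=C1\CC[C@](C)(O)[C@@](C)(CC/C=C(\C)CC/C=C(\C)C[C@H](O[Si](C)(C)C(C)(C)C)C=C(C)C)[C@@H]1CCCO | intermediate
46 | (Z)-enal diol with side-chain OTBS | C/C(C=O)=C1\CC[C@](C)(O)[C@@](C)(CC/C=C(\C)CC/C=C(\C)C[C@H](O[Si](C)(C)C(C)(C)C)C=C(C)C)[C@@H]1CCCO | intermediate
47 | (Z)-enal triol with free (S)-allylic alcohol | C/C(C=O)=C1\CC[C@](C)(O)[C@@](C)(CC/C=C(\C)CC/C=C(\C)C[C@H](O)C=C(C)C)[C@@H]1CCCO | intermediate
48 | CNP0161066.1 | C/C(C=O)=C1\CC[C@](C)(O)[C@@](C)(CC/C=C(\C)CC/C=C(\C)C[C@H](O)[C@H]2OC2(C)C)[C@@H]1CCCO | target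

Correction to line 42: its SMILES is I/C=C(\C)CC/C=C(\C)C[C@H](O[Si](C)(C)C(C)(C)C)C=C(C)C (one CH2 between the second alkene and the carbinol carbon), as used in 43–48.

**Step count and risks**

Total step count: 32 (25 on the ring line, 7 for the side chain). Longest linear sequence: 25 steps (steps 1–20 and 28–32, from 3-methylcyclohex-2-en-1-one).

Steps most likely to fail:

Step 18. Proton loss from the triflyloxycarbenium ion may go toward the methyl group (terminal triflate) or give the wrong alkene geometry, because the bulky pyridine base reaches the hindered C1–H with difficulty. The fallback places the enol double bond under equilibrium control before the triflate is made. Setting out from keto mesylate 24, Me3SiI/(Me3Si)2NH in CH2Cl2 (−20 °C → rt) should give the more substituted, thermodynamic trimethylsilyl enol ether F1 with its oxygen syn to C6. Fluoride-induced exchange (CsF, PhNTf2, DME, rt) then converts it into enol triflate 25, where the route is rejoined.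

Step 28. The borane sits on a chain next to a quaternary carbon and may transmetalate slowly, so that protodeboronation and reduction of the iodide outrun coupling. The fallback changes the organometallic partner to zinc through an isolated halide. Setting out from 28, the borane 43 is oxidised (NaBO3·4H2O) to the primary alcohol F2. This is turned into the primary iodide F3 (I2, PPh3, imidazole, 0 °C, which the hindered spiro-epoxide should tolerate) and then into the alkylzinc iodide F4 (Zn dust, LiCl, THF). Negishi coupling of F4 with alkenyl iodide 42 (Pd(PPh3)4, THF) returns to 44.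

Step 4. The diastereomeric salts may fail to crystallise or may co-crystallise, so that no enrichment is reached. The fallback replaces salt formation by chromatographic enantioseparation. Setting out from racemic hemiester 6, esterification (MeI, K2CO3, DMF) gives the racemic dimethyl ester F5. This is separated on a preparative chiral stationary phase (amylose tris(3,5-dimethylphenylcarbamate), hexane/2-propanol), and the enantiomer with the configuration of 10 rejoins the route at 10.

Further compounds
F1 | step 18 | (Z)-trimethylsilyl enol ether of 24 (C1=C(CH3)OSiMe3, oxygen syn to C6) | C/C(O[Si](C)(C)C)=C1\CC[C@](COS(C)(=O)=O)(O[Si](C)(C)C(C)(C)C)[C@@](C)(C=C)[C@@H]1CCCOC(=O)C(C)(C)C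
F2 | step 28 | primary alcohol: 28 with C5 β-CH2CH2OH | C/C(C(=O)OC)=C1\CC[C@@]2(CO2)[C@@](C)(CCO)[C@@H]1CCCOC(=O)C(C)(C)C
F3 | step 28 | primary iodide: 28 with C5 β-CH2CH2I | C/C(C(=O)OC)=C1\CC[C@@]2(CO2)[C@@](C)(CCI)[C@@H]1CCCOC(=O)C(C)(C)C
F4 | step 28 | alkylzinc iodide: 28 with C5 β-CH2CH2ZnI | C/C(C(=O)OC)=C1\CC[C@@]2(CO2)[C@@](C)(CC[Zn]I)[C@@H]1CCCOC(=O)C(C)(C)C
F5 | step 4 | racemic dimethyl ester (racemate of 10, one enantiomer drawn) | [C@H]12CC[C@](C=C2C)(O[Si](C)(C)C(C)(C)C)[C@@](C)(C(=O)OC)[C@H]1C(=O)OC
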